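Everything rests on cutting ring C, the benzene, into three alkynes. The key step exploits its substitution pattern: the adjacent carbons bearing the quaternary stereocentre Cq and the lactone carbonyl come from an ynoate, while the two CH carbons and the two carbons shared with ring D come from a C2-symmetric 1,7-diyne whose four-carbon tether is the future quinone. One rhodium-catalysed (2+2+2) cycloaddition forms three C–C bonds and closes ring C and the ring D carbocycle, with the congested aryl–Cq bond already in place. The precursors are tert-butyl ynoate 8, whose Cq is set by an enantioselective Diels–Alder reaction, and bis(silyloxy) diyne 14.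

Key step: step 11

Remarks on the chemistry
- Ring letters: A = cyclohexene carrying Cq; B = seven-membered enol lactone; C = benzene; D = quinone; E = 1,4-thiazine 1,1-dioxide.
- The carboxyl group of the ynoate is carried as a tert-butyl ester, because an ester next to the hindered Cq is best unmasked by acid. The carbon skeleton of the ynoate is unchanged.
- Assumption: by the accepted pre-transition-state model for 2-substituted acroleins, the oxazaborolidinium ion from (R)-diphenylprolinol exposes the Cα Si face of methacrolein. If the sense were found to be opposite, the antipodal catalyst would be used with no other change.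
- Transient stereo-elements (the ring A silyloxy centre in 4–7, the enol ether geometry in 16) are drawn as the expected major isomers. Minor isomers converge on the same later compounds.

Step 1
Reactants: 1 (E)-2-methylbut-2-enal (tiglic aldehyde)
Product: 2 (1E)-1-[(tert-butyldimethylsilyl)oxy]-2-methylbuta-1,3-diene
Conditions: TBSOTf, Et3N, Et2O, 0 °C → rt
Reagents that add atoms: TBSOTf (tert-butyldimethylsilyl trifluoromethanesulfonate), CC(C)(C)[Si](C)(C)OS(=O)(=O)C(F)(F)F
Why: Silyl dienol ether formation by O-silylation and γ-deprotonation of the enal; the 1E isomer should predominate and is the only one able to reach the s-cis geometry needed next.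

Step 2
Reactants: 2 (1E)-1-[(tert-butyldimethylsilyl)oxy]-2-methylbuta-1,3-diene; 3 methacrolein
Product: 4 (1R,2S)-2-[(tert-butyldimethylsilyl)oxy]-1,3-dimethylcyclohex-3-ene-1-carbaldehyde
Conditions: (R)-3,3-diphenyl-1-(o-tolyl)tetrahydro-1H,3H-pyrrolo[1,2-c][1,3,2]oxazaborole + HN(SO2CF3)2 (20 mol% each), CH2Cl2, −78 °C
Reagents that add atoms: none
Why: Chiral Lewis acid catalysed Diels–Alder reaction in which the silyloxy terminus of the diene bonds to the α-carbon of the coordinated enal (ortho rule) and the catalyst screens one face of the s-trans enal, so that the diene adds to the Cα Si face and sets the quaternary carbon as 1R; the endo adduct (silyloxy cis to formyl, 2S) is expected to prevail and this second centre is erased in step 6.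

Step 3
Reactants: 4 (1R,2S)-2-[(tert-butyldimethylsilyl)oxy]-1,3-dimethylcyclohex-3-ene-1-carbaldehyde
Product: 5 tert-butyl{[(1S,6S)-6-ethynyl-2,6-dimethylcyclohex-2-en-1-yl]oxy}dimethylsilane
Conditions: dimethyl (1-diazo-2-oxopropyl)phosphonate, K2CO3, MeOH, 0 °C → rt
Reagents that add atoms: dimethyl (1-diazo-2-oxopropyl)phosphonate, COP(=O)(OC)C(=[N+]=[N-])C(C)=O
Why: Seyferth–Gilbert homologation in the Ohira–Bestmann form, in which the diazophosphonate anion adds to the non-enolisable aldehyde and the alkylidene carbene rearranges to the terminal alkyne; the quaternary centre is untouched (its descriptor changes from R to S only because the priorities change).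

Step 4
Reactants: 5 tert-butyl{[(1S,6S)-6-ethynyl-2,6-dimethylcyclohex-2-en-1-yl]oxy}dimethylsilane
Product: 6 tert-butyl 3-[(1S,2S)-2-[(tert-butyldimethylsilyl)oxy]-1,3-dimethylcyclohex-3-en-1-yl]prop-2-ynoate
Conditions: n-BuLi, THF, −78 °C; then Boc2O, −78 → 0 °C
Reagents that add atoms: di-tert-butyl dicarbonate, CC(C)(C)OC(=O)OC(=O)OC(C)(C)C
Why: Deprotonation of the terminal alkyne and C-acylation of the lithium acetylide give the tert-butyl ynoate, the silyl ether keeping the ring A oxygen inert to the base.

Step 5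
Reactants: 6 tert-butyl 3-[(1S,2S)-2-[(tert-butyldimethylsilyl)oxy]-1,3-dimethylcyclohex-3-en-1-yl]prop-2-ynoate
Product: 7 tert-butyl 3-[(1S,2S)-2-hydroxy-1,3-dimethylcyclohex-3-en-1-yl]prop-2-ynoate
Conditions: HF·pyridine, THF, 0 °C → rt
Reagents that add atoms: none
Why: Fluoride-driven cleavage of the allylic silyl ether under mildly acidic conditions that spare the ynoate and the tert-butyl ester.

Step 6
Reactants: 7 tert-butyl 3-[(1S,2S)-2-hydroxy-1,3-dimethylcyclohex-3-en-1-yl]prop-2-ynoate
Product: 8 tert-butyl 3-[(1S)-1,3-dimethyl-2-oxocyclohex-3-en-1-yl]prop-2-ynoate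
Conditions: Dess–Martin periodinane, CH2Cl2, 0 °C → rt
Reagents that add atoms: none
Why: Dess–Martin oxidation of the secondary allylic alcohol gives the ring A enone and removes the transient carbinol centre, so both Diels–Alder diastereomers converge on one compound.

Step 7
Reactants: 9 succinyl chloride; 10 bis(trimethylsilyl)acetylene (two equivalents, one for each acyl chloride)
Product: 11 1,8-bis(trimethylsilyl)octa-1,7-diyne-3,6-dione
Conditions: 10 (2.2 equiv), AlCl3 (2.2 equiv), CH2Cl2, 0 °C
Reagents that add atoms: bis(trimethylsilyl)acetylene (the second equivalent of 10), C[Si](C)(C)C#C[Si](C)(C)C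
Why: Twofold Friedel–Crafts-type acyldesilylation, in which each AlCl3-activated acyl chloride end of 9 attacks its own molecule of 10 at a silicon-bearing carbon with loss of Me3SiCl, so that two molecules of 10 are consumed per molecule of 9; each ynone formed is too deactivated to react at its remaining silyl group.

Step 8
Reactants: 11 1,8-bis(trimethylsilyl)octa-1,7-diyne-3,6-dione
Product: 12 (3R,6R)-1,8-bis(trimethylsilyl)octa-1,7-diyne-3,6-diol
Conditions: RuCl[(R,R)-TsDPEN](p-cymene) (2 mol%), i-PrOH, rt
Reagents that add atoms: none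
Why: Noyori–Ikariya asymmetric transfer hydrogenation of ynones, in which the (R,R)-TsDPEN ruthenium hydride delivers hydride to the same face of each alkynyl ketone and sets both carbinol centres as R under catalyst control.

Step 9
Reactants: 12 (3R,6R)-1,8-bis(trimethylsilyl)octa-1,7-diyne-3,6-diol
Product: 13 (3R,6R)-3,6-bis[(tert-butyldimethylsilyl)oxy]-1,8-bis(trimethylsilyl)octa-1,7-diyne
Conditions: TBSCl (2.5 equiv), imidazole, DMF, rt
Reagents that add atoms: tert-butyldimethylsilyl chloride, CC(C)(C)[Si](C)(C)Cl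
Why: Imidazole-promoted silylation of the two propargylic alcohols, which leaves the carbinol centres untouched.

Step 10
Reactants: 13 (3R,6R)-3,6-bis[(tert-butyldimethylsilyl)oxy]-1,8-bis(trimethylsilyl)octa-1,7-diyne
Product: 14 (3R,6R)-3,6-bis[(tert-butyldimethylsilyl)oxy]octa-1,7-diyne
Conditions: K2CO3 (cat.), MeOH, rt
Reagents that add atoms: none
Why: Methoxide-mediated protodesilylation removes only the alkynyl C–SiMe3 groups, the O-silyl ethers being stable to K2CO3 in methanol.

Step 11
Reactants: 8 tert-butyl 3-[(1S)-1,3-dimethyl-2-oxocyclohex-3-en-1-yl]prop-2-ynoate; 14 (3R,6R)-3,6-bis[(tert-butyldimethylsilyl)oxy]octa-1,7-diyne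
Product: 15 tert-butyl (5R,8R)-5,8-bis[(tert-butyldimethylsilyl)oxy]-3-[(1S)-1,3-dimethyl-2-oxocyclohex-3-en-1-yl]-5,6,7,8-tetrahydronaphthalene-2-carboxylate
Conditions: [Rh(cod)2]BF4 (10 mol%), rac-BINAP (10 mol%), pre-activated with H2, CH2Cl2, rt → 40 °C, 14 (1.5 equiv) added over 6 h
Reagents that add atoms: none
Why: Oxidative coupling of the two tethered alkynes of 14 on the cationic monovalent rhodium–bisphosphine centre should give a bicyclic rhodacyclopentadiene (trivalent rhodium), into which the electron-poor triple bond of 8 inserts before reductive elimination releases the benzene. The closest known reaction type is the cationic rhodium–bisphosphine cross-cyclotrimerisation of 1,6- and 1,7-diynes with alkynoates. The carbocycle that becomes ring D closes in the oxidative coupling, because its two alkynes are joined by a four-carbon chain, and ring C closes in the final C–C reductive elimination from the seven-membered rhodacycle. No stereocentre is formed: Cq and the two silyloxy centres are spectators, and the C2 axis of 14 means that either orientation of 8 leads to the same product, so no regiochemical question arises. The selectivity needed is cross- over homo-cyclotrimerisation, which slow addition of 14 secures together with the fact that 8 is too hindered and electron-poor to trimerise on its own. Because the new ring is built around a triple bond that already carries Cq, no coupling at the congested aryl–Cq junction is required.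

Step 12
Reactants: 15 tert-butyl (5R,8R)-5,8-bis[(tert-butyldimethylsilyl)oxy]-3-[(1S)-1,3-dimethyl-2-oxocyclohex-3-en-1-yl]-5,6,7,8-tetrahydronaphthalene-2-carboxylate
Product: 16 tert-butyl (5R,8R)-5,8-bis[(tert-butyldimethylsilyl)oxy]-3-[(1S,2E)-2-(methoxymethylidene)-1,3-dimethylcyclohex-3-en-1-yl]-5,6,7,8-tetrahydronaphthalene-2-carboxylate
Conditions: Ph3P(CH2OMe)Cl, KN(SiMe3)2, THF, 0 → 50 °C
Reagents that add atoms: (methoxymethyl)triphenylphosphonium chloride, COC[P+](c1ccccc1)(c1ccccc1)c1ccccc1.[Cl-]
Why: Wittig methoxymethylenation with the non-stabilised potassium ylide, which adds 1,2 to the cross-conjugated ketone and is inert to the tert-butyl ester and the silyl ethers; the enol ether geometry is irrelevant because it is hydrolysed next.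

Step 13
Reactants: 16 tert-butyl (5R,8R)-5,8-bis[(tert-butyldimethylsilyl)oxy]-3-[(1S,2E)-2-(methoxymethylidene)-1,3-dimethylcyclohex-3-en-1-yl]-5,6,7,8-tetrahydronaphthalene-2-carboxylate
Product: 17 tert-butyl (5R,8R)-3-[(1S)-2-formyl-1,3-dimethylcyclohex-2-en-1-yl]-5,8-dihydroxy-5,6,7,8-tetrahydronaphthalene-2-carboxylate
Conditions: 48% aq. HF, MeCN, 0 °C → rt
Reagents that add atoms: water, O
Why: Aqueous HF cleaves both benzylic silyl ethers and hydrolyses the dienol ether (protonation at its remote carbon, then hydration of the conjugated oxocarbenium ion) to the tetrasubstituted enal, while the tert-butyl ester should survive.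

Step 14
Reactants: 17 tert-butyl (5R,8R)-3-[(1S)-2-formyl-1,3-dimethylcyclohex-2-en-1-yl]-5,8-dihydroxy-5,6,7,8-tetrahydronaphthalene-2-carboxylate
Product: 20 tert-butyl 3-[(1S)-2-formyl-1,3-dimethylcyclohex-2-en-1-yl]-5,8-dioxo-5,8-dihydronaphthalene-2-carboxylate, via tetralin-1,4-dione 18 (not isolated), via naphthalene-1,4-diol 19 (not isolated)
Conditions: Dess–Martin periodinane (3.5 equiv), CH2Cl2, rt; then Et3N (cat.)
Reagents that add atoms: none
Why: Dess–Martin oxidation of both benzylic alcohols gives tetralin-1,4-dione 18, whose base-catalysed enolisation aromatises ring D to naphthalene-1,4-diol 19, which the remaining periodinane oxidises to the quinone.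

Step 15
Reactants: 20 tert-butyl 3-[(1S)-2-formyl-1,3-dimethylcyclohex-2-en-1-yl]-5,8-dioxo-5,8-dihydronaphthalene-2-carboxylate
Product: 22 quinone enol lactone comprising rings A–D of the target with the quinone CH=CH still unsubstituted (S at Cq), via carboxylic acid 21 (not isolated)
Conditions: TFA, CH2Cl2, rt; concentrate; then TsOH·H2O (10 mol%), toluene, 4 Å MS, 80 °C
Reagents that add atoms: none
Why: Acidolysis of the tert-butyl ester (loss of 2-methylpropene) followed by acid-catalysed dehydrative enol lactonisation, in which the acid adds to the protonated aldehyde, water leaves to give an acyloxy allyl cation, and loss of a ring A allylic proton gives the conjugated dienol lactone (ring B).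

Step 16
Reactants: 22 quinone enol lactone (rings A–D); 23 hypotaurine (2-aminoethanesulfinic acid)
Product: 27 target CNP0348176.1, via sulfonyl hydroquinone 24 (not isolated), via sulfonylquinone 25 (not isolated), via thiazine hydroquinone 26 (not isolated)
Conditions: 23 (1.2 equiv), MeCN/H2O (1:1), rt; then Co(salen) (5 mol%), O2 (1 atm), rt
Reagents that add atoms: none
Why: Hypotaurine annulation, in which the sulfinate of the zwitterion (nitrogen still protonated) adds in a Michael sense to the quinone carbon β to the more electron-poor carbonyl (the one attached to the ring C carbon para to the lactone carbonyl) to give 24, aerobic oxidation gives sulfonylquinone 25, and six-membered aza-Michael closure to 26 with reoxidation forms ring E with S and N placed as in the target; the bias is electronic and moderate, so a regioisomer may have to be removed by chromatography.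

Compound list
1 | (E)-2-methylbut-2-enal (tiglic aldehyde) | C/C=C(\C)C=O | starting material
2 | (1E)-1-[(tert-butyldimethylsilyl)oxy]-2-methylbuta-1,3-diene | C=C/C(C)=C/O[Si](C)(C)C(C)(C)C | intermediate
3 | methacrolein | C=C(C)C=O | starting material
4 | (1R,2S)-2-[(tert-butyldimethylsilyl)oxy]-1,3-dimethylcyclohex-3-ene-1-carbaldehyde | CC1=CCC[C@](C=O)(C)[C@H]1O[Si](C)(C)C(C)(C)C | intermediate
5 | tert-butyl{[(1S,6S)-6-ethynyl-2,6-dimethylcyclohex-2-en-1-yl]oxy}dimethylsilane | CC1=CCC[C@](C#C)(C)[C@H]1O[Si](C)(C)C(C)(C)C | intermediate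
6 | tert-butyl 3-[(1S,2S)-2-[(tert-butyldimethylsilyl)oxy]-1,3-dimethylcyclohex-3-en-1-yl]prop-2-ynoate | CC1=CCC[C@](C#CC(=O)OC(C)(C)C)(C)[C@H]1O[Si](C)(C)C(C)(C)C | intermediate
7 | tert-butyl 3-[(1S,2S)-2-hydroxy-1,3-dimethylcyclohex-3-en-1-yl]prop-2-ynoate | CC1=CCC[C@](C#CC(=O)OC(C)(C)C)(C)[C@H]1O | intermediate
8 | tert-butyl 3-[(1S)-1,3-dimethyl-2-oxocyclohex-3-en-1-yl]prop-2-ynoate | CC1=CCC[C@](C#CC(=O)OC(C)(C)C)(C)C1=O | intermediate
9 | succinyl chloride | O=C(Cl)CCC(=O)Cl | starting material
10 | bis(trimethylsilyl)acetylene | C[Si](C)(C)C#C[Si](C)(C)C | starting material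
11 | 1,8-bis(trimethylsilyl)octa-1,7-diyne-3,6-dione | C[Si](C)(C)C#CC(=O)CCC(=O)C#C[Si](C)(C)C | intermediate
12 | (3R,6R)-1,8-bis(trimethylsilyl)octa-1,7-diyne-3,6-diol | C[Si](C)(C)C#C[C@H](O)CC[C@@H](O)C#C[Si](C)(C)C | intermediate
13 | (3R,6R)-3,6-bis[(tert-butyldimethylsilyl)oxy]-1,8-bis(trimethylsilyl)octa-1,7-diyne | C[Si](C)(C)C#C[C@H](O[Si](C)(C)C(C)(C)C)CC[C@@H](O[Si](C)(C)C(C)(C)C)C#C[Si](C)(C)C | intermediate
14 | (3R,6R)-3,6-bis[(tert-butyldimethylsilyl)oxy]octa-1,7-diyne | C#C[C@H](O[Si](C)(C)C(C)(C)C)CC[C@@H](O[Si](C)(C)C(C)(C)C)C#C | intermediate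
15 | tert-butyl (5R,8R)-5,8-bis[(tert-butyldimethylsilyl)oxy]-3-[(1S)-1,3-dimethyl-2-oxocyclohex-3-en-1-yl]-5,6,7,8-tetrahydronaphthalene-2-carboxylate | CC1=CCC[C@](c2cc3c(cc2C(=O)OC(C)(C)C)[C@H](O[Si](C)(C)C(C)(C)C)CC[C@H]3O[Si](C)(C)C(C)(C)C)(C)C1=O | intermediate
16 | tert-butyl (5R,8R)-5,8-bis[(tert-butyldimethylsilyl)oxy]-3-[(1S,2E)-2-(methoxymethylidene)-1,3-dimethylcyclohex-3-en-1-yl]-5,6,7,8-tetrahydronaphthalene-2-carboxylate | CO/C=C1\C(C)=CCC[C@@]1(C)c1cc2c(cc1C(=O)OC(C)(C)C)[C@H](O[Si](C)(C)C(C)(C)C)CC[C@H]2O[Si](C)(C)C(C)(C)C | intermediate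
17 | tert-butyl (5R,8R)-3-[(1S)-2-formyl-1,3-dimethylcyclohex-2-en-1-yl]-5,8-dihydroxy-5,6,7,8-tetrahydronaphthalene-2-carboxylate | O=CC1=C(C)CCC[C@@]1(C)c1cc2c(cc1C(=O)OC(C)(C)C)[C@H](O)CC[C@H]2O | intermediate
18 | tert-butyl 3-[(1S)-2-formyl-1,3-dimethylcyclohex-2-en-1-yl]-5,8-dioxo-5,6,7,8-tetrahydronaphthalene-2-carboxylate (tetralin-1,4-dione, not isolated) | O=CC1=C(C)CCC[C@@]1(C)c1cc2c(cc1C(=O)OC(C)(C)C)C(=O)CCC2=O | intermediate
19 | tert-butyl 3-[(1S)-2-formyl-1,3-dimethylcyclohex-2-en-1-yl]-5,8-dihydroxynaphthalene-2-carboxylate (naphthalene-1,4-diol, not isolated) | O=CC1=C(C)CCC[C@@]1(C)c1cc2c(cc1C(=O)OC(C)(C)C)c(O)ccc2O | intermediate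
20 | tert-butyl 3-[(1S)-2-formyl-1,3-dimethylcyclohex-2-en-1-yl]-5,8-dioxo-5,8-dihydronaphthalene-2-carboxylate | O=CC1=C(C)CCC[C@@]1(C)c1cc2c(cc1C(=O)OC(C)(C)C)C(=O)C=CC2=O | intermediate
21 | 3-[(1S)-2-formyl-1,3-dimethylcyclohex-2-en-1-yl]-5,8-dioxo-5,8-dihydronaphthalene-2-carboxylic acid (not isolated) | O=CC1=C(C)CCC[C@@]1(C)c1cc2c(cc1C(=O)O)C(=O)C=CC2=O | intermediate
22 | quinone enol lactone, rings A–D of the target: ring A 1,3-diene carrying Cq (S), seven-membered enol lactone, benzene and unsubstituted 1,4-quinone | CC1=CCC[C@]2(C)C1=COC(=O)c1cc3c(cc12)C(=O)C=CC3=O | intermediate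
23 | hypotaurine (2-aminoethanesulfinic acid) | NCCS(=O)O | starting material
24 | hydroquinone of 22 carrying a (2-aminoethyl)sulfonyl group on the ring D CH carbon adjacent to the C–OH carbon that is bonded to the ring C carbon para to the Cq-bearing carbon (not isolated) | CC1=CCC[C@]2(C)C1=COC(=O)c1cc3c(O)c(S(=O)(=O)CCN)cc(O)c3cc12 | intermediate
25 | quinone form of 24: enol lactone quinone carrying the (2-aminoethyl)sulfonyl group on the same ring D carbon (sulfonylquinone, not isolated) | CC1=CCC[C@]2(C)C1=COC(=O)c1cc3c(cc12)C(=O)C=C(C3=O)S(=O)(=O)CCN | intermediate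
26 | hydroquinone form of the target: ring E closed, ring D as the 1,4-diol (thiazine hydroquinone, not isolated) | CC1=CCC[C@]2(C)C1=COC(=O)c1cc3c(O)c4c(c(O)c3cc12)NCCS4(=O)=O | intermediate
27 | CNP0348176.1, (S)-configured pentacyclic thiazine dioxide quinone enol lactone | CC1=CCC[C@]2(C)C1=COC(=O)c1cc3c(cc12)C(=O)C1=C(C3=O)S(=O)(=O)CCN1 | target

Total step count: 16
Longest linear sequence: 12 steps (steps 1–6, then 11–16); the diyne branch (steps 7–10) joins at step 11.

Steps most likely to fail

Step 11. Self-cyclotrimerisation or oligomerisation of the terminal diyne may outrun insertion of the ynoate, whose triple bond is shielded by the quaternary carbon. The fallback closes the two rings in separate operations and sets out from 14 (with 8). Palladium-catalysed reductive cyclisation of 14 (Pd2(dba)3·CHCl3, a zerovalent palladium source, with AcOH and Et3SiH in toluene) would close the ring D carbocycle first and give (3R,6R)-3,6-bis[(tert-butyldimethylsilyl)oxy]-1,2-dimethylidenecyclohexane F1. This s-cis-locked diene would undergo a Diels–Alder reaction with ynoate 8 (toluene, 110 °C, or EtAlCl2 promotion) to give the cyclohexa-1,4-diene tert-butyl (5R,8R)-5,8-bis[(tert-butyldimethylsilyl)oxy]-3-[(1S)-1,3-dimethyl-2-oxocyclohex-3-en-1-yl]-1,4,5,6,7,8-hexahydronaphthalene-2-carboxylate F2. Dehydrogenation with DDQ would aromatise ring C and rejoin the route at 15.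

Step 12. The ylide may fail to add to the ketone, which is flanked by Cq and a methyl-bearing alkene carbon, or may only deprotonate the enone at its γ-position. The fallback installs the carbon as a smaller methylene unit and sets out from 15. Takai–Lombardo methylenation (Zn, CH2Br2, TiCl4, THF/CH2Cl2) should give tert-butyl (5R,8R)-5,8-bis[(tert-butyldimethylsilyl)oxy]-3-[(1R)-1,3-dimethyl-2-methylidenecyclohex-3-en-1-yl]-5,6,7,8-tetrahydronaphthalene-2-carboxylate F3, with the same spatial arrangement at Cq (the descriptor changes with the priorities). Hydroboration of the exocyclic alkene with 9-BBN, with hydrogen delivered to the face opposite the aryl group, then NaBO3 oxidation, should give tert-butyl (5R,8R)-5,8-bis[(tert-butyldimethylsilyl)oxy]-3-[(1R,2S)-2-(hydroxymethyl)-1,3-dimethylcyclohex-3-en-1-yl]-5,6,7,8-tetrahydronaphthalene-2-carboxylate F4. Aqueous HF in MeCN should then give tert-butyl (5R,8R)-5,8-dihydroxy-3-[(1R,2S)-2-(hydroxymethyl)-1,3-dimethylcyclohex-3-en-1-yl]-5,6,7,8-tetrahydronaphthalene-2-carboxylate F5. Dess–Martin periodinane followed by catalytic Et3N should give tert-butyl 3-[(1R,2S)-2-formyl-1,3-dimethylcyclohex-3-en-1-yl]-5,8-dioxo-5,8-dihydronaphthalene-2-carboxylate F6. Under the conditions of step 15 (TFA, then TsOH in toluene) F6 should lose 2-methylpropene and water and rejoin the route at 22.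

Step 16. The first C–S bond may form with insufficient regiocontrol if free amine competes with the sulfinate as the first nucleophile, and the amine may also open the enol lactone. The fallback fixes the order of bond formation with a protecting group and sets out from 22 (with 23). Hypotaurine 23 would be converted with Boc2O and NaOH into sodium 2-[(tert-butoxycarbonyl)amino]ethanesulfinate F7. In aqueous MeCN with AcOH, F7 can add to 22 only through sulfur, giving the Boc-protected sulfonyl hydroquinone F8, a neutral compound whose regioisomer can be removed on silica. TFA would remove the Boc group and rejoin the route at 24 (as its salt), which after neutralisation is carried through the aerobic closure of step 16 to 27.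

Further compounds
F1 | step 11 | (3R,6R)-3,6-bis[(tert-butyldimethylsilyl)oxy]-1,2-dimethylidenecyclohexane | C=C1[C@H](O[Si](C)(C)C(C)(C)C)CC[C@@H](O[Si](C)(C)C(C)(C)C)C1=C
F2 | step 11 | tert-butyl (5R,8R)-5,8-bis[(tert-butyldimethylsilyl)oxy]-3-[(1S)-1,3-dimethyl-2-oxocyclohex-3-en-1-yl]-1,4,5,6,7,8-hexahydronaphthalene-2-carboxylate | CC1=CCC[C@](C=2CC3=C(CC=2C(=O)OC(C)(C)C)[C@H](O[Si](C)(C)C(C)(C)C)CC[C@H]3O[Si](C)(C)C(C)(C)C)(C)C1=O
F3 | step 12 | tert-butyl (5R,8R)-5,8-bis[(tert-butyldimethylsilyl)oxy]-3-[(1R)-1,3-dimethyl-2-methylidenecyclohex-3-en-1-yl]-5,6,7,8-tetrahydronaphthalene-2-carboxylate | CC1=CCC[C@](c2cc3c(cc2C(=O)OC(C)(C)C)[C@H](O[Si](C)(C)C(C)(C)C)CC[C@H]3O[Si](C)(C)C(C)(C)C)(C)C1=C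
F4 | step 12 | tert-butyl (5R,8R)-5,8-bis[(tert-butyldimethylsilyl)oxy]-3-[(1R,2S)-2-(hydroxymethyl)-1,3-dimethylcyclohex-3-en-1-yl]-5,6,7,8-tetrahydronaphthalene-2-carboxylate | CC1=CCC[C@](c2cc3c(cc2C(=O)OC(C)(C)C)[C@H](O[Si](C)(C)C(C)(C)C)CC[C@H]3O[Si](C)(C)C(C)(C)C)(C)[C@H]1CO
F5 | step 12 | tert-butyl (5R,8R)-5,8-dihydroxy-3-[(1R,2S)-2-(hydroxymethyl)-1,3-dimethylcyclohex-3-en-1-yl]-5,6,7,8-tetrahydronaphthalene-2-carboxylate | CC1=CCC[C@](c2cc3c(cc2C(=O)OC(C)(C)C)[C@H](O)CC[C@H]3O)(C)[C@H]1CO
F6 | step 12 | tert-butyl 3-[(1R,2S)-2-formyl-1,3-dimethylcyclohex-3-en-1-yl]-5,8-dioxo-5,8-dihydronaphthalene-2-carboxylate | CC1=CCC[C@](c2cc3c(cc2C(=O)OC(C)(C)C)C(=O)C=CC3=O)(C)[C@H]1C=O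
F7 | step 16 | sodium 2-[(tert-butoxycarbonyl)amino]ethanesulfinate | [Na+].CC(C)(C)OC(=O)NCCS(=O)[O-]
F8 | step 16 | hydroquinone of 22 carrying a {2-[(tert-butoxycarbonyl)amino]ethyl}sulfonyl group at the position it occupies in 24 | CC1=CCC[C@]2(C)C1=COC(=O)c1cc3c(O)c(S(=O)(=O)CCNC(=O)OC(C)(C)C)cc(O)c3cc12
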